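**Retrosynthetic overview**

1. The route rests on the quinone ring of the right-hand half: C4 is a carbene carbon, C3 (ethyl) and C2 (the C2–O–C3' ether oxygen) are the two carbons of an ynol ether, and C1 is a carbon monoxide carbon. They are joined on the C4a–C8a edge of a 2,4,5-trimethoxyphenyl ring by a Dötz benzannulation, so the hindered tertiary ether is never made by substitution.
2. The alkyne partner is the but-1-ynyl ether of a tetralin in which C3' is already the quaternary carbinol carbon. C1', C2' and C4' are carried as methoxymethyl-protected carbinols, not as a C1'=C2' alkene, because an ynol ether with an allylic C–O bond would be lost by a [3,3] shift to a ketene as soon as it formed.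
3. The carbocycle of the trione half is made first (Wittig olefination, α-ethylation, cyclodehydration to a 2-ethyl-1-naphthol); C3' is then set by asymmetric hydroxylative dearomatisation, followed by dihydroxylation and ketone reduction. The quinone ring is the last ring formed.
4. After the annulation: oxidation to the quinone, acetal removal, oxidation of three carbinols to the 1',2',4'-trione, and cleavage of six methyl ethers.

Key step: step 12

Assumption: in step 6 whichever atropisomer of the biaryl iodane transfers oxygen to the required face of the naphthol is used.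
Assumption: the tetralin carbons C1, C3 and C4 (C4', C2' and C1' of the target) are drawn with the configurations expected from steps 7 and 8; all three become carbonyl carbons in step 15, so their epimers would serve equally.

**Route**

Step 1
Reactants: 1 5-bromo-2-hydroxy-3-methoxybenzaldehyde
Product: 2 2-hydroxy-3,5-dimethoxybenzaldehyde
Conditions: NaOMe, CuCl (10 mol %), MeOH–DMF, 110 °C; aq. HCl
Reagents that add atoms: sodium methoxide, [Na+].[O-]C
Why: Copper-catalysed Ullmann-type methoxylation of the aryl bromide, in which the phenoxide formed first shields the aldehyde from methoxide.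

Step 2
Reactants: 2 2-hydroxy-3,5-dimethoxybenzaldehyde
Product: 3 2,3,5-trimethoxybenzaldehyde
Conditions: MeI, K2CO3, DMF, rt
Reagents that add atoms: iodomethane, CI
Why: Williamson O-methylation of the phenol.

Step 3
Reactants: 3 2,3,5-trimethoxybenzaldehyde; 4 (2-carboxyethyl)triphenylphosphonium bromide
Product: 5 (E)-4-(2,3,5-trimethoxyphenyl)but-3-enoic acid
Conditions: NaN(SiMe3)2 (2.1 equiv), THF, −78 °C to rt; aq. HCl
Reagents that add atoms: none
Why: Wittig olefination with the carboxylate-bearing ylide should give mainly the E β,γ-unsaturated acid, and the alkene geometry is lost in step 5 in any case.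

Step 4
Reactants: 5 (E)-4-(2,3,5-trimethoxyphenyl)but-3-enoic acid; 6 iodoethane
Product: 7 (E)-2-ethyl-4-(2,3,5-trimethoxyphenyl)but-3-enoic acid (racemic)
Conditions: LiN(i-Pr)2 (2.2 equiv), THF, −78 °C; then 6, −78 to 0 °C; aq. HCl
Reagents that add atoms: none
Why: Alkylation of the dienolate dianion of a β,γ-unsaturated acid, which reacts at the α-carbon; the new centre is racemic and is erased on aromatisation.

Step 5
Reactants: 7 (E)-2-ethyl-4-(2,3,5-trimethoxyphenyl)but-3-enoic acid
Product: 9 2-ethyl-5,6,8-trimethoxynaphthalen-1-ol, via naphthyl acetate 8 (not isolated)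
Conditions: Ac2O, NaOAc, 140 °C; then K2CO3, MeOH, rt, argon
Reagents that add atoms: none
Why: Cyclodehydration of a 4-arylbut-3-enoic acid through its mixed anhydride (Friedel–Crafts-type acylation at the only free ortho carbon, activated by ortho and para methoxy groups) and enolisation give the 1-naphthyl acetate, which is cleaved by methanolysis in the same pot.

Step 6
Reactants: 9 2-ethyl-5,6,8-trimethoxynaphthalen-1-ol
Product: 10 (R)-2-ethyl-2-hydroxy-5,6,8-trimethoxynaphthalen-1(2H)-one
Conditions: 2,2'-diiodyl-6,6'-dimethoxy-1,1'-biphenyl (1.1 equiv, atropisomer chosen to give the R quinol), THF, −40 °C to rt; then aq. Na2S2O4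
Reagents that add atoms: 2,2'-diiodyl-6,6'-dimethoxy-1,1'-biphenyl, COc1cccc(I(=O)=O)c1-c1c(OC)cccc1I(=O)=O
Why: Hydroxylative phenol dearomatisation: the naphthol binds to pentavalent iodine and oxygen is delivered intramolecularly to the ethyl-bearing ortho carbon, the axially chiral biaryl choosing the face (reagent control) and so setting the C2 carbinol centre that becomes C3' of the target.

Step 7
Reactants: 10 (R)-2-ethyl-2-hydroxy-5,6,8-trimethoxynaphthalen-1(2H)-one
Product: 11 (2R,3R,4R)-2-ethyl-2,3,4-trihydroxy-5,6,8-trimethoxy-3,4-dihydronaphthalen-1(2H)-one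
Conditions: OsO4 (5 mol %), Me3NO·2H2O, CH2Cl2, rt
Reagents that add atoms: trimethylamine N-oxide, C[N+](C)(C)[O-]; water, O
Why: Catalytic cis-dihydroxylation of the styrene-type alkene under non-aqueous, hydrogen-bond-directing conditions should occur on the face of the tertiary hydroxyl, which is also the face away from ethyl, so C3 and C4 are set syn to the C2 hydroxyl by substrate control.

Step 8
Reactants: 11 (2R,3R,4R)-2-ethyl-2,3,4-trihydroxy-5,6,8-trimethoxy-3,4-dihydronaphthalen-1(2H)-one
Product: 12 (1R,2S,3R,4R)-2-ethyl-5,6,8-trimethoxy-1,2,3,4-tetrahydronaphthalene-1,2,3,4-tetraol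
Conditions: NaBH4, MeOH, 0 °C
Reagents that add atoms: none
Why: Borohydride reduction of the aryl ketone, with hydride expected on the hydroxyl-bearing face away from the ethyl group to give the 1,2-trans diol (substrate control at C1).

Step 9
Reactants: 12 (1R,2S,3R,4R)-2-ethyl-5,6,8-trimethoxy-1,2,3,4-tetrahydronaphthalene-1,2,3,4-tetraol
Product: 13 (1R,2S,3R,4R)-2-ethyl-5,6,8-trimethoxy-1,3,4-tris(methoxymethoxy)-1,2,3,4-tetrahydronaphthalen-2-ol
Conditions: MeOCH2Cl (4 equiv), i-Pr2NEt, Bu4NI (cat.), CH2Cl2, 0 to 40 °C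
Reagents that add atoms: chloromethyl methyl ether, COCCl
Why: Acetal-forming O-alkylation protects the three secondary hydroxyls while the tertiary hydroxyl, flanked by two branched carbons, reacts far more slowly; acetal ethers are chosen because, unlike silyl ethers, they cannot migrate to the neighbouring alkoxide in step 10.

Step 10
Reactants: 13 (1R,2S,3R,4R)-2-ethyl-5,6,8-trimethoxy-1,3,4-tris(methoxymethoxy)-1,2,3,4-tetrahydronaphthalen-2-ol; 14 trichloroethylene; 6 iodoethane
Product: 17 (1R,2S,3R,4R)-2-(but-1-yn-1-yloxy)-2-ethyl-5,6,8-trimethoxy-1,3,4-tris(methoxymethoxy)-1,2,3,4-tetrahydronaphthalene, via dichlorovinyl ether 15 (not isolated), via lithium alkynyl ether 16 (not isolated)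
Conditions: KH, THF, 0 °C to rt; 14, −50 °C to rt; then n-BuLi (2.4 equiv), −78 to −40 °C; then 6, HMPA, −40 °C to rt
Reagents that add atoms: none
Why: One-pot ynol ether synthesis: the potassium alkoxide adds to dichloroacetylene generated from trichloroethylene, n-BuLi converts the E-dichlorovinyl ether by elimination and chlorine–lithium exchange into the lithium alkynyl ether, and this is alkylated by iodoethane; no C–O bond at C2 is broken, so the stereocentre is untouched.

Step 11
Reactants: 18 1-bromo-2,4,5-trimethoxybenzene; 19 chromium hexacarbonyl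
Product: 22 pentacarbonyl[methoxy(2,4,5-trimethoxyphenyl)methylidene]chromium, via aryllithium 20 (not isolated), via lithium acylchromate 21 (not isolated)
Conditions: n-BuLi, THF, −78 °C; Cr(CO)6, −78 °C to rt; then Me3OBF4, CH2Cl2–H2O, 0 °C
Reagents that add atoms: trimethyloxonium tetrafluoroborate, C[O+](C)C.F[B-](F)(F)F
Why: Standard alkoxycarbene complex synthesis: bromine–lithium exchange, addition of the aryllithium to a carbonyl ligand of zerovalent chromium, and O-methylation of the acylchromate.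

Step 12
Reactants: 22 pentacarbonyl[methoxy(2,4,5-trimethoxyphenyl)methylidene]chromium; 17 (1R,2S,3R,4R)-2-(but-1-yn-1-yloxy)-2-ethyl-5,6,8-trimethoxy-1,3,4-tris(methoxymethoxy)-1,2,3,4-tetrahydronaphthalene
Product: 23 3-ethyl-2-{[(1R,2S,3R,4R)-2-ethyl-5,6,8-trimethoxy-1,3,4-tris(methoxymethoxy)-1,2,3,4-tetrahydronaphthalen-2-yl]oxy}-4,5,7,8-tetramethoxynaphthalen-1-ol
Conditions: 22 (1.5 equiv), THF (degassed, 0.05 M), 50 °C, argon; then air, MeCN, rt
Reagents that add atoms: none
Why: Dötz benzannulation: the ethyl-bearing, nucleophilic carbon of the ynol ether bonds to the carbene carbon of 22 (after loss of one carbonyl ligand, eased by the ortho-methoxy group), giving an alkenyl(alkoxy)carbene with the oxygen-bearing carbon on chromium, and carbonyl insertion then gives a metal-bound aryl vinylketene (C4–C3 and C2–C1 formed). The quinone-ring carbocycle is closed by 6π-electrocyclisation of this ketene onto the only free ortho carbon of the trimethoxyphenyl ring (C1–C8a), and tautomerisation gives the 4-methoxy-1-naphthol, which air frees from chromium. The closest known reaction is the benzannulation of aryl(methoxy)carbene complexes of zerovalent chromium with alkynyl ethers, which places the alkoxy group next to the phenolic carbon. No stereocentre is formed and the quaternary C2 of the tetralin is not involved. The step needs regioselective insertion (oxygen-bearing alkyne carbon next to the carbonyl-derived C1), secured jointly by the polarisation of the ynol ether and the bulk of its tert-alkoxy end, and phenol rather than indene formation, favoured by THF and the methoxycarbene. Working at 50 °C keeps the tert-alkyl ynol ether below the temperature of retro-ene loss of ketene, and the absence of an allylic or benzylic C–O bond at C2 excludes a sigmatropic shift of the alkyne.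

Step 13
Reactants: 23 3-ethyl-2-{[(1R,2S,3R,4R)-2-ethyl-5,6,8-trimethoxy-1,3,4-tris(methoxymethoxy)-1,2,3,4-tetrahydronaphthalen-2-yl]oxy}-4,5,7,8-tetramethoxynaphthalen-1-ol
Product: 24 3-ethyl-2-{[(1R,2S,3R,4R)-2-ethyl-5,6,8-trimethoxy-1,3,4-tris(methoxymethoxy)-1,2,3,4-tetrahydronaphthalen-2-yl]oxy}-5,7,8-trimethoxynaphthalene-1,4-dione
Conditions: PhI(OAc)2 (1.1 equiv), MeCN–H2O (4:1), 0 °C
Reagents that add atoms: water, O
Why: Two-electron oxidation of the 4-methoxy-1-naphthol (oxidative demethylation: water adds at C4 and methanol is lost) gives the 1,4-quinone; the free naphthol is oxidised far faster than the aryl methyl ethers of either ring.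

Step 14
Reactants: 24 3-ethyl-2-{[(1R,2S,3R,4R)-2-ethyl-5,6,8-trimethoxy-1,3,4-tris(methoxymethoxy)-1,2,3,4-tetrahydronaphthalen-2-yl]oxy}-5,7,8-trimethoxynaphthalene-1,4-dione
Product: 25 3-ethyl-2-{[(1R,2S,3R,4R)-2-ethyl-1,3,4-trihydroxy-5,6,8-trimethoxy-1,2,3,4-tetrahydronaphthalen-2-yl]oxy}-5,7,8-trimethoxynaphthalene-1,4-dione
Conditions: Me3SiOTf, 2,2'-bipyridyl, CH2Cl2, 0 °C to rt; then H2O
Reagents that add atoms: none
Why: Silyl-triflate-mediated cleavage of the three methoxymethyl acetals, buffered by bipyridyl, and hydrolysis of the resulting pyridinium acetals should free the carbinols without base or strong acid, sparing the quinonyl ether (a vinylogous ester); the triol is used at once.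

Step 15
Reactants: 25 3-ethyl-2-{[(1R,2S,3R,4R)-2-ethyl-1,3,4-trihydroxy-5,6,8-trimethoxy-1,2,3,4-tetrahydronaphthalen-2-yl]oxy}-5,7,8-trimethoxynaphthalene-1,4-dione
Product: 26 (3S)-3-ethyl-3-[(3-ethyl-5,7,8-trimethoxy-1,4-dioxo-1,4-dihydronaphthalen-2-yl)oxy]-5,7,8-trimethoxynaphthalene-1,2,4(3H)-trione
Conditions: 2-iodoxybenzoic acid (IBX, 8 equiv), DMSO, rt to 40 °C
Reagents that add atoms: none
Why: Alcohol oxidation with a λ5-iodane, which converts 1,2-diols into 1,2-diketones without C–C cleavage, takes all three carbinols to ketones; the absence of base avoids β-elimination of the quinonyloxy group from the intermediate α-hydroxy ketone, and the quaternary C3' is untouched.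

Step 16
Reactants: 26 (3S)-3-ethyl-3-[(3-ethyl-5,7,8-trimethoxy-1,4-dioxo-1,4-dihydronaphthalen-2-yl)oxy]-5,7,8-trimethoxynaphthalene-1,2,4(3H)-trione
Product: 27 (3S)-3-ethyl-3-[(3-ethyl-5,7,8-trihydroxy-1,4-dioxo-1,4-dihydronaphthalen-2-yl)oxy]-5,7,8-trihydroxynaphthalene-1,2,4(3H)-trione (CNP0325426.1)
Conditions: BBr3 (12 equiv), CH2Cl2, −78 to 0 °C; then H2O
Reagents that add atoms: none
Why: Lewis-acid cleavage of the six aryl methyl ethers (peri-methoxy groups assisted by carbonyl chelation, the 7- and 7'-methoxy groups by the neighbouring borate); the C3'–O bond lies between two carbonyl carbons and cannot ionise, so the ether link and the stereocentre should survive.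

**Compound list**

1 | 5-bromo-2-hydroxy-3-methoxybenzaldehyde | O=Cc1cc(Br)cc(OC)c1O | starting material
2 | 2-hydroxy-3,5-dimethoxybenzaldehyde | O=Cc1cc(OC)cc(OC)c1O | intermediate
3 | 2,3,5-trimethoxybenzaldehyde | O=Cc1cc(OC)cc(OC)c1OC | intermediate
4 | (2-carboxyethyl)triphenylphosphonium bromide | OC(=O)CC[P+](c1ccccc1)(c1ccccc1)c1ccccc1.[Br-] | starting material
5 | (E)-4-(2,3,5-trimethoxyphenyl)but-3-enoic acid | OC(=O)C/C=C/c1cc(OC)cc(OC)c1OC | intermediate
6 | iodoethane | CCI | starting material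
7 | (E)-2-ethyl-4-(2,3,5-trimethoxyphenyl)but-3-enoic acid (racemic) | CCC(C(=O)O)/C=C/c1cc(OC)cc(OC)c1OC | intermediate
8 | 2-ethyl-5,6,8-trimethoxynaphthalen-1-yl acetate | CCc1ccc2c(OC)c(OC)cc(OC)c2c1OC(C)=O | intermediate (not isolated)
9 | 2-ethyl-5,6,8-trimethoxynaphthalen-1-ol | CCc1ccc2c(OC)c(OC)cc(OC)c2c1O | intermediate
10 | (R)-2-ethyl-2-hydroxy-5,6,8-trimethoxynaphthalen-1(2H)-one | O[C@]1(CC)C=Cc2c(OC)c(OC)cc(OC)c2C1=O | intermediate
11 | (2R,3R,4R)-2-ethyl-2,3,4-trihydroxy-5,6,8-trimethoxy-3,4-dihydronaphthalen-1(2H)-one | O[C@]1(CC)[C@H](O)[C@H](O)c2c(OC)c(OC)cc(OC)c2C1=O | intermediate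
12 | (1R,2S,3R,4R)-2-ethyl-5,6,8-trimethoxy-1,2,3,4-tetrahydronaphthalene-1,2,3,4-tetraol | O[C@]1(CC)[C@H](O)[C@H](O)c2c(OC)c(OC)cc(OC)c2[C@H]1O | intermediate
13 | (1R,2S,3R,4R)-2-ethyl-5,6,8-trimethoxy-1,3,4-tris(methoxymethoxy)-1,2,3,4-tetrahydronaphthalen-2-ol | O[C@]1(CC)[C@H](OCOC)[C@H](OCOC)c2c(OC)c(OC)cc(OC)c2[C@H]1OCOC | intermediate
14 | trichloroethylene | ClC=C(Cl)Cl | starting material
15 | (1R,2S,3R,4R)-2-{[(E)-1,2-dichloroethenyl]oxy}-2-ethyl-5,6,8-trimethoxy-1,3,4-tris(methoxymethoxy)-1,2,3,4-tetrahydronaphthalene | Cl/C=C(/Cl)O[C@]1(CC)[C@H](OCOC)[C@H](OCOC)c2c(OC)c(OC)cc(OC)c2[C@H]1OCOC | intermediate (not isolated)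
16 | lithium 2-{[(1R,2S,3R,4R)-2-ethyl-5,6,8-trimethoxy-1,3,4-tris(methoxymethoxy)-1,2,3,4-tetrahydronaphthalen-2-yl]oxy}ethynide | [Li]C#CO[C@]1(CC)[C@H](OCOC)[C@H](OCOC)c2c(OC)c(OC)cc(OC)c2[C@H]1OCOC | intermediate (not isolated)
17 | (1R,2S,3R,4R)-2-(but-1-yn-1-yloxy)-2-ethyl-5,6,8-trimethoxy-1,3,4-tris(methoxymethoxy)-1,2,3,4-tetrahydronaphthalene | CCC#CO[C@]1(CC)[C@H](OCOC)[C@H](OCOC)c2c(OC)c(OC)cc(OC)c2[C@H]1OCOC | intermediate (key-step precursor)
18 | 1-bromo-2,4,5-trimethoxybenzene | COc1cc(OC)c(Br)cc1OC | starting material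
19 | chromium hexacarbonyl | O=C=[Cr](=C=O)(=C=O)(=C=O)(=C=O)=C=O | starting material
20 | (2,4,5-trimethoxyphenyl)lithium | [Li]c1cc(OC)c(OC)cc1OC | intermediate (not isolated)
21 | lithium pentacarbonyl[oxido(2,4,5-trimethoxyphenyl)methylidene]chromate | [Li+].[O-]C(=[Cr](=C=O)(=C=O)(=C=O)(=C=O)=C=O)c1cc(OC)c(OC)cc1OC | intermediate (not isolated)
22 | pentacarbonyl[methoxy(2,4,5-trimethoxyphenyl)methylidene]chromium | COC(=[Cr](=C=O)(=C=O)(=C=O)(=C=O)=C=O)c1cc(OC)c(OC)cc1OC | intermediate (key-step precursor)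
23 | 3-ethyl-2-{[(1R,2S,3R,4R)-2-ethyl-5,6,8-trimethoxy-1,3,4-tris(methoxymethoxy)-1,2,3,4-tetrahydronaphthalen-2-yl]oxy}-4,5,7,8-tetramethoxynaphthalen-1-ol | CCc1c(OC)c2c(OC)cc(OC)c(OC)c2c(O)c1O[C@]1(CC)[C@H](OCOC)[C@H](OCOC)c2c(OC)c(OC)cc(OC)c2[C@H]1OCOC | intermediate (key-step product)
24 | 3-ethyl-2-{[(1R,2S,3R,4R)-2-ethyl-5,6,8-trimethoxy-1,3,4-tris(methoxymethoxy)-1,2,3,4-tetrahydronaphthalen-2-yl]oxy}-5,7,8-trimethoxynaphthalene-1,4-dione | CCC1=C(O[C@]2(CC)[C@H](OCOC)[C@H](OCOC)c3c(OC)c(OC)cc(OC)c3[C@H]2OCOC)C(=O)c2c(OC)c(OC)cc(OC)c2C1=O | intermediate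
25 | 3-ethyl-2-{[(1R,2S,3R,4R)-2-ethyl-1,3,4-trihydroxy-5,6,8-trimethoxy-1,2,3,4-tetrahydronaphthalen-2-yl]oxy}-5,7,8-trimethoxynaphthalene-1,4-dione | CCC1=C(O[C@]2(CC)[C@H](O)[C@H](O)c3c(OC)c(OC)cc(OC)c3[C@H]2O)C(=O)c2c(OC)c(OC)cc(OC)c2C1=O | intermediate
26 | (3S)-3-ethyl-3-[(3-ethyl-5,7,8-trimethoxy-1,4-dioxo-1,4-dihydronaphthalen-2-yl)oxy]-5,7,8-trimethoxynaphthalene-1,2,4(3H)-trione | CCC1=C(O[C@]2(CC)C(=O)C(=O)c3c(OC)c(OC)cc(OC)c3C2=O)C(=O)c2c(OC)c(OC)cc(OC)c2C1=O | intermediate
27 | (3S)-3-ethyl-3-[(3-ethyl-5,7,8-trihydroxy-1,4-dioxo-1,4-dihydronaphthalen-2-yl)oxy]-5,7,8-trihydroxynaphthalene-1,2,4(3H)-trione | CCC1=C(O[C@]2(CC)C(=O)C(=O)c3c(O)c(O)cc(O)c3C2=O)C(=O)c2c(O)c(O)cc(O)c2C1=O | target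

**Step count and risks**

Total step count: 16. Longest linear sequence: 15 steps (steps 1–10, then 12–16); step 11 is the second branch.

Steps most likely to fail:

1. Step 12. The alkoxy-stabilised alkenylcarbene formed after alkyne insertion may stall before carbonyl insertion or divert to cyclobutenone, indene or furan products, and the crowded tert-alkyl ynol ether may fragment by retro-ene loss of ketene before it is consumed. Fallback, setting out from 9 and 13 and coming back at 24: the ether bond is made by conjugate addition–elimination instead of annulation. Para-oxidation of naphthol 9 with (KSO3)2NO in buffered aqueous acetone gives 2-ethyl-5,6,8-trimethoxynaphthalene-1,4-dione F1. Bromine with NaOAc in acetic acid (addition, then loss of hydrogen bromide) gives 2-bromo-3-ethyl-5,7,8-trimethoxynaphthalene-1,4-dione F2. The potassium alkoxide of 13 (KH, THF, 18-crown-6, −20 °C) then displaces bromide from F2 to give 24.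

2. Step 10. Addition of the very hindered tertiary alkoxide to dichloroacetylene may be slower than the decomposition of dichloroacetylene, leaving 13 unchanged. Fallback, setting out from 13 and coming back at 17: the alkyne carbon is attached as a formate and then homologated. Acetic formic anhydride and pyridine give (1R,2S,3R,4R)-2-ethyl-5,6,8-trimethoxy-1,3,4-tris(methoxymethoxy)-1,2,3,4-tetrahydronaphthalen-2-yl formate F3. Dibromomethylenation of the formate carbonyl with CBr4 and PPh3 gives the 2,2-dibromoethenyl ether F4. n-BuLi (2.2 equiv, −78 °C) converts F4 by elimination and bromine–lithium exchange into the same lithium alkynyl ether 16, which iodoethane 6 in HMPA alkylates to 17.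

3. Step 6. Facial discrimination in the oxygen transfer may be poor, or oxidation may go to the para carbon C4 and give the quinone instead of the quinol. Fallback, setting out from 7 and coming back at 10: the stereocentre is set by enolate hydroxylation of a tetralone. Hydrogenation of 7 (H2, Pd on carbon, EtOAc) gives 2-ethyl-4-(2,3,5-trimethoxyphenyl)butanoic acid F5. Friedel–Crafts cyclisation with (CF3CO)2O in CF3CO2H gives 2-ethyl-5,6,8-trimethoxy-3,4-dihydronaphthalen-1(2H)-one F6. Hydroxylation of its sodium enolate (NaN(SiMe3)2, THF, −78 °C) with the enantiomer of (8,8-dichlorocamphorylsulfonyl)oxaziridine that delivers the R alcohol gives (R)-2-ethyl-2-hydroxy-5,6,8-trimethoxy-3,4-dihydronaphthalen-1(2H)-one F7. Benzylic bromination (N-bromosuccinimide, (PhCO2)2, light, PhCF3) gives (2R)-4-bromo-2-ethyl-2-hydroxy-5,6,8-trimethoxy-3,4-dihydronaphthalen-1(2H)-one F8, and dehydrobromination with DBU gives 10.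

Further compounds
F1 | step 12 | 2-ethyl-5,6,8-trimethoxynaphthalene-1,4-dione | CCC1=CC(=O)c2c(OC)c(OC)cc(OC)c2C1=O
F2 | step 12 | 2-bromo-3-ethyl-5,7,8-trimethoxynaphthalene-1,4-dione | CCC1=C(Br)C(=O)c2c(OC)c(OC)cc(OC)c2C1=O
F3 | step 10 | (1R,2S,3R,4R)-2-ethyl-5,6,8-trimethoxy-1,3,4-tris(methoxymethoxy)-1,2,3,4-tetrahydronaphthalen-2-yl formate | O=CO[C@]1(CC)[C@H](OCOC)[C@H](OCOC)c2c(OC)c(OC)cc(OC)c2[C@H]1OCOC
F4 | step 10 | (1R,2S,3R,4R)-2-[(2,2-dibromoethenyl)oxy]-2-ethyl-5,6,8-trimethoxy-1,3,4-tris(methoxymethoxy)-1,2,3,4-tetrahydronaphthalene | BrC(Br)=CO[C@]1(CC)[C@H](OCOC)[C@H](OCOC)c2c(OC)c(OC)cc(OC)c2[C@H]1OCOC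
F5 | step 6 | 2-ethyl-4-(2,3,5-trimethoxyphenyl)butanoic acid (racemic) | CCC(CCc1cc(OC)cc(OC)c1OC)C(=O)O
F6 | step 6 | 2-ethyl-5,6,8-trimethoxy-3,4-dihydronaphthalen-1(2H)-one (racemic) | CCC1CCc2c(OC)c(OC)cc(OC)c2C1=O
F7 | step 6 | (R)-2-ethyl-2-hydroxy-5,6,8-trimethoxy-3,4-dihydronaphthalen-1(2H)-one | O[C@]1(CC)CCc2c(OC)c(OC)cc(OC)c2C1=O
F8 | step 6 | (2R)-4-bromo-2-ethyl-2-hydroxy-5,6,8-trimethoxy-3,4-dihydronaphthalen-1(2H)-one (both C4 epimers) | O[C@]1(CC)CC(Br)c2c(OC)c(OC)cc(OC)c2C1=O
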